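**Plan**
- Retrosynthesis: first cut the C1–Cα bond of the propenal arm (Suzuki–Miyaura coupling on a C1 bromide), then the C5–O5 aryl ether bond of ring B (Ullmann closure), then O4–C8' and C7'–C8' together (three-component carbene coupling).
- Enabling feature: ring A is the propenal arene (C1 side chain, C3 OMe, C4–O4, C5–O5), ring B the dioxane O5–C7'–C8'–O4, ring C the guaiacyl group on C7'. C8' is bonded to O4, C7' and C9', the three bonds a diazoacetate carbon makes when a phenol O–H and then an aldehyde capture it.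
- Forward: phenol 1, ethyl diazoacetate 2 and vanillin acetate 3 give the open O4–C8'(C9')–C7' chain in one step. Ester reduction and silylation follow, ring B closes at C5, the propenal unit is coupled at C1, and the silyl groups are removed. Rings A and C are bought.
- Stereochemistry: C7' and C8' are both set in the key step by a chiral BINOL phosphoric acid as the threo (2R,3S) pair. Ring closure with retention turns threo into trans, that is (7'S,8'S).

Key step: step 1

The sense of induction of the phosphoric acid cannot be assigned with confidence by analogy. The enantiomer of TRIP, 3,3'-bis(2,4,6-triisopropylphenyl)-1,1'-binaphthyl-2,2'-diyl hydrogen phosphate, that leads to the drawn configuration is identified by a first run.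

Step 1
Reactants: 1 2,4-dibromo-6-methoxyphenol; 2 ethyl diazoacetate; 3 4-formyl-2-methoxyphenyl acetate (vanillin acetate)
Product: 5 ethyl (2R,3S)-3-[4-(acetyloxy)-3-methoxyphenyl]-2-(2,4-dibromo-6-methoxyphenoxy)-3-hydroxypropanoate, via ester enol 4 (not isolated)
Conditions: Rh2(OAc)4 (2 mol %), TRIP (10 mol %) of the handedness that delivers (2R,3S)-5, 4 Å MS, CH2Cl2, −20 °C; 3 (2 equiv); 2 (1.5 equiv) by syringe pump over 4 h
Reagents that add atoms: none
Why: Proposed new method: Rh2(OAc)4 (a divalent rhodium carboxylate) decomposes 2 to an electrophilic carbene that O4–H of phenol 1 captures as a rhodium-associated oxonium ylide, which relaxes to the hydrogen-bonded ester enol 4; inside the chiral phosphate this enol adds through C8' to the carbonyl carbon of 3, forming C7'–C8' after O4–C8' and before C8' is protonated. The closest known reaction type is the Rh2(OAc)4/chiral phosphoric acid three-component coupling of aryl diazoacetates with alcohols and imines or activated aldehydes, together with the phosphoric-acid-mediated asymmetric O–H insertion of phenols, in which the same enol is intercepted by a proton instead of a carbon electrophile; an unsubstituted diazoacetate combined with an aryl aldehyde has no direct counterpart. No ring is closed in this step, so no mode of closure applies. C8' and C7' should arise together in one closed, doubly hydrogen-bonded transition state (P=O to the enol O–H, P–OH to the aldehyde oxygen), in which the 3,3'-aryl walls of the BINOL phosphate select the enol face and the aldehyde face and thereby both the threo relationship and the (2R,3S) absolute sense. The step needs C–C bond formation to outrun the 1,2-proton shift to the plain O–H insertion ester, and needs the carbene to choose the phenol oxygen over the aldehyde oxygen; the O-acetyl group should secure both by making the carbonyl carbon of 3 more electrophilic and its oxygen less basic than in a silyl ether or free phenol analogue, supported by excess 3, low temperature and slow addition of 2. The bromides at C5 and C1 are inert to the carbene and are carried for the later ring closure and coupling.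

Step 2
Reactants: 5 ethyl (2R,3S)-3-[4-(acetyloxy)-3-methoxyphenyl]-2-(2,4-dibromo-6-methoxyphenoxy)-3-hydroxypropanoate
Product: 6 (1S,2S)-2-(2,4-dibromo-6-methoxyphenoxy)-1-(4-hydroxy-3-methoxyphenyl)propane-1,3-diol
Conditions: LiBH4 (4 equiv), THF, 0 °C to rt; then 1 M HCl to pH 6 at 0 °C
Reagents that add atoms: none
Why: Lithium borohydride reduction of the activated α-aryloxy ester to the primary alcohol should also remove the aryl acetate as ethanol, while the aryl bromides are untouched and C8' is reduced out of its enolisable position before it can epimerise (the descriptor at C8' changes from R to S only because the CIP priorities change).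

Step 3
Reactants: 6 (1S,2S)-2-(2,4-dibromo-6-methoxyphenoxy)-1-(4-hydroxy-3-methoxyphenyl)propane-1,3-diol
Product: 7 (1S,2S)-2-(2,4-dibromo-6-methoxyphenoxy)-1-{3-methoxy-4-[(triisopropylsilyl)oxy]phenyl}-3-[(triisopropylsilyl)oxy]propan-1-ol
Conditions: TIPSCl (2.3 equiv), imidazole (5 equiv), DMF, 0 °C to rt
Reagents that add atoms: triisopropylsilyl chloride, CC(C)[Si](Cl)(C(C)C)C(C)C
Why: Imidazole-promoted silylation with the bulky chlorosilane should take the phenol and the primary hydroxyl but not the flanked secondary benzylic hydroxyl at C7', which is the nucleophile needed in step 4.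

Step 4
Reactants: 7 (1S,2S)-2-(2,4-dibromo-6-methoxyphenoxy)-1-{3-methoxy-4-[(triisopropylsilyl)oxy]phenyl}-3-[(triisopropylsilyl)oxy]propan-1-ol
Product: 8 (2S,3S)-7-bromo-5-methoxy-2-{3-methoxy-4-[(triisopropylsilyl)oxy]phenyl}-3-{[(triisopropylsilyl)oxy]methyl}-2,3-dihydro-1,4-benzodioxine (trans)
Conditions: CuI (10 mol %), 3,4,7,8-tetramethyl-1,10-phenanthroline (20 mol %), Cs2CO3 (2 equiv), toluene (0.02 M), 110 °C
Reagents that add atoms: none
Why: In this intramolecular Ullmann-type copper-catalysed O-arylation the C7' alkoxide binds copper and delivers it to the neighbouring C5–Br to close the six-membered ring B, the remote C1–Br having no tethered nucleophile, and because no bond to C7' or C8' is broken the threo chain should become the trans (2S,3S) ring.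

Step 5
Reactants: 8 (2S,3S)-7-bromo-5-methoxy-2-{3-methoxy-4-[(triisopropylsilyl)oxy]phenyl}-3-{[(triisopropylsilyl)oxy]methyl}-2,3-dihydro-1,4-benzodioxine; 9 (E)-2-(3,3-diethoxyprop-1-en-1-yl)-4,4,5,5-tetramethyl-1,3,2-dioxaborolane
Product: 11 (2E)-3-[(2S,3S)-8-methoxy-3-{3-methoxy-4-[(triisopropylsilyl)oxy]phenyl}-2-{[(triisopropylsilyl)oxy]methyl}-2,3-dihydro-1,4-benzodioxin-6-yl]prop-2-enal, via diethyl acetal 10 (not isolated)
Conditions: Pd(dppf)Cl2 (5 mol %), K3PO4 (3 equiv), 1,4-dioxane/H2O 5:1, 80 °C; then 1 M HCl, THF, 0 °C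
Reagents that add atoms: water, O
Why: Suzuki–Miyaura coupling of the one remaining C1–Br with the alkenyl boronate should transfer the three-carbon unit with retention of the E geometry, and the allylic diethyl acetal is then hydrolysed by cold dilute acid under conditions that leave both silyl ethers and ring B in place.

Step 6
Reactants: 11 (2E)-3-[(2S,3S)-8-methoxy-3-{3-methoxy-4-[(triisopropylsilyl)oxy]phenyl}-2-{[(triisopropylsilyl)oxy]methyl}-2,3-dihydro-1,4-benzodioxin-6-yl]prop-2-enal
Product: 12 (2E)-3-[(2S,3S)-3-(4-hydroxy-3-methoxyphenyl)-2-(hydroxymethyl)-8-methoxy-2,3-dihydro-1,4-benzodioxin-6-yl]prop-2-enal, (7'S,8'S)-nocomtal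
Conditions: TBAF (3 equiv), AcOH (3 equiv), THF, 0 °C to rt
Reagents that add atoms: none
Why: Fluoride-mediated desilylation should cleave the aryl and the primary alkyl silyl ether in one operation, and the acetic acid buffer keeps the liberated phenol protonated so that neither the enal nor the benzylic C7'–O5 ether is exposed to phenoxide.

**Compound list**
1 | 2,4-dibromo-6-methoxyphenol | COc1cc(Br)cc(Br)c1O | starting material
2 | ethyl diazoacetate | CCOC(=O)C=[N+]=[N-] | starting material
3 | 4-formyl-2-methoxyphenyl acetate (vanillin acetate) | CC(=O)Oc1ccc(C=O)cc1OC | starting material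
4 | 2-(2,4-dibromo-6-methoxyphenoxy)-1-ethoxyethen-1-ol, the ester enol released from the rhodium-associated oxonium ylide (double-bond geometry not fixed; not isolated) | CCOC(O)=COc1c(Br)cc(Br)cc1OC | intermediate
5 | ethyl (2R,3S)-3-[4-(acetyloxy)-3-methoxyphenyl]-2-(2,4-dibromo-6-methoxyphenoxy)-3-hydroxypropanoate (threo; C2 = C8', C3 = C7') | CCOC(=O)[C@H](Oc1c(Br)cc(Br)cc1OC)[C@@H](O)c1ccc(OC(C)=O)c(OC)c1 | intermediate
6 | (1S,2S)-2-(2,4-dibromo-6-methoxyphenoxy)-1-(4-hydroxy-3-methoxyphenyl)propane-1,3-diol | OC[C@H](Oc1c(Br)cc(Br)cc1OC)[C@@H](O)c1ccc(O)c(OC)c1 | intermediate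
7 | (1S,2S)-2-(2,4-dibromo-6-methoxyphenoxy)-1-{3-methoxy-4-[(triisopropylsilyl)oxy]phenyl}-3-[(triisopropylsilyl)oxy]propan-1-ol | CC(C)[Si](OC[C@H](Oc1c(Br)cc(Br)cc1OC)[C@@H](O)c1ccc(O[Si](C(C)C)(C(C)C)C(C)C)c(OC)c1)(C(C)C)C(C)C | intermediate
8 | (2S,3S)-7-bromo-5-methoxy-2-{3-methoxy-4-[(triisopropylsilyl)oxy]phenyl}-3-{[(triisopropylsilyl)oxy]methyl}-2,3-dihydro-1,4-benzodioxine (trans; C2 = C7', C3 = C8') | COc1cc([C@@H]2Oc3cc(Br)cc(OC)c3O[C@H]2CO[Si](C(C)C)(C(C)C)C(C)C)ccc1O[Si](C(C)C)(C(C)C)C(C)C | intermediate
9 | (E)-2-(3,3-diethoxyprop-1-en-1-yl)-4,4,5,5-tetramethyl-1,3,2-dioxaborolane | CCOC(OCC)/C=C/B1OC(C)(C)C(C)(C)O1 | starting material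
10 | (2S,3S)-7-[(1E)-3,3-diethoxyprop-1-en-1-yl]-5-methoxy-2-{3-methoxy-4-[(triisopropylsilyl)oxy]phenyl}-3-{[(triisopropylsilyl)oxy]methyl}-2,3-dihydro-1,4-benzodioxine (not isolated) | COc1cc([C@@H]2Oc3cc(/C=C/C(OCC)OCC)cc(OC)c3O[C@H]2CO[Si](C(C)C)(C(C)C)C(C)C)ccc1O[Si](C(C)C)(C(C)C)C(C)C | intermediate
11 | (2E)-3-[(2S,3S)-8-methoxy-3-{3-methoxy-4-[(triisopropylsilyl)oxy]phenyl}-2-{[(triisopropylsilyl)oxy]methyl}-2,3-dihydro-1,4-benzodioxin-6-yl]prop-2-enal | COc1cc([C@@H]2Oc3cc(/C=C/C=O)cc(OC)c3O[C@H]2CO[Si](C(C)C)(C(C)C)C(C)C)ccc1O[Si](C(C)C)(C(C)C)C(C)C | intermediate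
12 | (2E)-3-[(2S,3S)-3-(4-hydroxy-3-methoxyphenyl)-2-(hydroxymethyl)-8-methoxy-2,3-dihydro-1,4-benzodioxin-6-yl]prop-2-enal, (7'S,8'S)-nocomtal | COc1cc([C@@H]2Oc3cc(/C=C/C=O)cc(OC)c3O[C@H]2CO)ccc1O | target

Total step count: 6
Longest linear sequence: 6 steps (1 to 12)

**Steps most likely to fail**

1. Step 1. The enol may be protonated at C8' (1,2-proton shift to the O–H insertion ester) faster than it adds to the aldehyde, or the addition may run with poor threo or facial selectivity. The fallback uses known chemistry, sets out from phenol 1 and comes back to the route at triol 6. Williamson alkylation of 1 with chloroacetic acid (aq NaOH, reflux) should give 2-(2,4-dibromo-6-methoxyphenoxy)acetic acid F1. Acylation of (R)-4-benzyloxazolidin-2-one through the pivaloyl mixed anhydride (PivCl, Et3N, LiCl, THF, −20 °C to rt) should give (R)-4-benzyl-3-[2-(2,4-dibromo-6-methoxyphenoxy)acetyl]oxazolidin-2-one F2. Its Z boron enolate (Bu2BOTf, iPr2NEt, CH2Cl2, −78 °C) should add to aldehyde 3 in an Evans syn aldol reaction to give (R)-4-benzyl-3-[(2R,3S)-3-[4-(acetyloxy)-3-methoxyphenyl]-2-(2,4-dibromo-6-methoxyphenoxy)-3-hydroxypropanoyl]oxazolidin-2-one F3. This is the same threo array, with the auxiliary fixing the absolute sense. LiBH4 (THF, 0 °C) then removes the auxiliary and the acetate to give 6. Loss of the acetate during the aldol work-up would be harmless, since it is removed at this point in any case.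

2. Step 4. Oxidative addition of copper into the electron-rich C5–Br bond may be slow at 110 °C, and during that time the C9' silyl group can migrate to the C7' alkoxide, so that ring closure runs through O9'. The fallback changes the approach by exchanging the halogens before the closure, so that the ring forms from an aryl iodide at a lower temperature; it sets out from 7 and comes back at acetal 10. A base-free copper-catalysed aromatic Finkelstein exchange (CuI, trans-N,N'-dimethylcyclohexane-1,2-diamine, NaI, 1,4-dioxane, 110 °C) should give (1S,2S)-2-(2,4-diiodo-6-methoxyphenoxy)-1-{3-methoxy-4-[(triisopropylsilyl)oxy]phenyl}-3-[(triisopropylsilyl)oxy]propan-1-ol F4. Ullmann closure (CuI, 3,4,7,8-tetramethyl-1,10-phenanthroline, Cs2CO3, toluene, 70 °C) should give (2S,3S)-7-iodo-5-methoxy-2-{3-methoxy-4-[(triisopropylsilyl)oxy]phenyl}-3-{[(triisopropylsilyl)oxy]methyl}-2,3-dihydro-1,4-benzodioxine F5. This iodide is coupled with 9 under the conditions of step 5 to give 10 and then 11.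

3. Step 5. Hot aqueous phosphate may cleave the aryl silyl ether, after which the phenoxide can open ring B at C7' (quinone methide formation); alternatively boronate 9 may protodeboronate before transmetalation. The fallback avoids base and palladium; it sets out from 8 and comes back at 11. Bromine–lithium exchange (n-BuLi, THF, −78 °C) and quenching with DMF should give (2S,3S)-8-methoxy-3-{3-methoxy-4-[(triisopropylsilyl)oxy]phenyl}-2-{[(triisopropylsilyl)oxy]methyl}-2,3-dihydro-1,4-benzodioxine-6-carbaldehyde F6. A Wittig reaction with (triphenylphosphoranylidene)acetaldehyde (toluene, 80 °C) should then give the E enal 11.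

**Further compounds**
F1 | step 1 | 2-(2,4-dibromo-6-methoxyphenoxy)acetic acid | OC(=O)COc1c(Br)cc(Br)cc1OC
F2 | step 1 | (R)-4-benzyl-3-[2-(2,4-dibromo-6-methoxyphenoxy)acetyl]oxazolidin-2-one | O=C1OC[C@@H](Cc2ccccc2)N1C(=O)COc1c(Br)cc(Br)cc1OC
F3 | step 1 | (R)-4-benzyl-3-[(2R,3S)-3-[4-(acetyloxy)-3-methoxyphenyl]-2-(2,4-dibromo-6-methoxyphenoxy)-3-hydroxypropanoyl]oxazolidin-2-one | O=C1OC[C@@H](Cc2ccccc2)N1C(=O)[C@H](Oc1c(Br)cc(Br)cc1OC)[C@@H](O)c1ccc(OC(C)=O)c(OC)c1
F4 | step 4 | (1S,2S)-2-(2,4-diiodo-6-methoxyphenoxy)-1-{3-methoxy-4-[(triisopropylsilyl)oxy]phenyl}-3-[(triisopropylsilyl)oxy]propan-1-ol | CC(C)[Si](OC[C@H](Oc1c(I)cc(I)cc1OC)[C@@H](O)c1ccc(O[Si](C(C)C)(C(C)C)C(C)C)c(OC)c1)(C(C)C)C(C)C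
F5 | step 4 | (2S,3S)-7-iodo-5-methoxy-2-{3-methoxy-4-[(triisopropylsilyl)oxy]phenyl}-3-{[(triisopropylsilyl)oxy]methyl}-2,3-dihydro-1,4-benzodioxine | COc1cc([C@@H]2Oc3cc(I)cc(OC)c3O[C@H]2CO[Si](C(C)C)(C(C)C)C(C)C)ccc1O[Si](C(C)C)(C(C)C)C(C)C
F6 | step 5 | (2S,3S)-8-methoxy-3-{3-methoxy-4-[(triisopropylsilyl)oxy]phenyl}-2-{[(triisopropylsilyl)oxy]methyl}-2,3-dihydro-1,4-benzodioxine-6-carbaldehyde | COc1cc([C@@H]2Oc3cc(C=O)cc(OC)c3O[C@H]2CO[Si](C(C)C)(C(C)C)C(C)C)ccc1O[Si](C(C)C)(C(C)C)C(C)C
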